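The closed vessel holds a substrate, a partner and a catalyst, and I left this note for whoever reads the next two flasks.

all flasks: substrate 0.80 M

| run | partner | free catalyst | remark | time |
|---|---|---|---|---|
| Thursday's | 0.56 M | 2.4 mM | run made earlier |  |
| Tuesday's | 0.56 M | 7.3 mM | run made earlier |  |
| gamma | 0.560 M | 12 mM |  | 60 h |
| theta | 0.560 M | 4.0 mM |  | 30 h |

| run | time / h | target / % | side product / % |
|---|---|---|---|
| Thursday's | 6.00 | 10 | 4 |
| Thursday's | 12.0 | 17 | 8 |
| Thursday's | 20.0 | 25 | 13 |
| Thursday's | 25.0 | 23 | 17 |
| Thursday's | 30.0 | 22 | 16 |
| Tuesday's | 2.50 | 15 | 5 |
| Tuesday's | 5.00 | 27 | 3 |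
| Tuesday's | 8.00 | 39 | 6 |
| Tuesday's | 15.0 | 46 | 11 |
| Tuesday's | 30.0 | 39 | 26 |

(scatter of a reading: 2 percentage points)

1. which one finishes higher in share of target in all that became target or side product ("neither" within 2 percentage points) (gamma / theta / neither)
2. share of target in all that became target or side product, gamma
3. share of target in all that became target or side product, theta

- percent here means substrate units held: one side product counts as two

I worked with the fraction left: f, the target still standing out of all target ever made. I took each target lost to take one substrate into a side product counted double, so target ever made is target plus half the side product, and the share asked equals f/(2−f). Substrate left is then the charge minus target and side product. On Tuesday's run that was 43.0% at 15.0 h and 35.0% at 30.0 h, while target fell from 46% to 39%. Supposing no new target was made between those readings, I read κ = 0.0353 M⁻¹ h⁻¹, target's fractional loss per hour per molar of substrate left, a pseudo-first-order loss while substrate is held.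

For gamma I held substrate at 35.0% and started the clock at 8.00 h, as if its target were all made by then, which gave f = 59.8% and a share of 42.7%. For theta I averaged f from both runs' last readings, 74.2%, which gave 58.9%.

The forecast said theta, with 38% for gamma and 59% for theta, calling the late decline “consistent with target plus substrate giving side product”. Its gamma lay below mine.

The flasks gave 46.4% for gamma and 56.8% for theta, so theta finished higher.

    partner + free catalyst → catalyst intermediate A (k = 56.6 M⁻¹ h⁻¹)
    catalyst intermediate A → catalyst intermediate B (k = 13.9 h⁻¹)
    substrate + catalyst intermediate B ⇌ catalyst intermediate C (K = 1.10 M⁻¹, k = 56.4 M⁻¹ h⁻¹)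
    catalyst intermediate C → free catalyst + target (k = 282 h⁻¹)
    substrate + target → side product (k = 0.0327 M⁻¹ h⁻¹)
    partner → decomposed reagent (k = 0.0553 h⁻¹)

At 6.49 h theta made target 6.97 times faster than it used it up. In gamma at 30.0 h, with partner at 0%, κ and the mean substrate turn 44.4% target into 35.9% by 60.0 h; the flask held 36.5%.

Theta left until 2.0 d, with substrate held at 45.1%, reckons to keep 79.5% of the target it held at 30 h, which gives a share of 40.5%. The computed flask gave 42.4%.

(The readings come from a simulation on assumed constants, noise included.)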